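**Retrosynthetic overview**
1. Target 8 (an achiral isoflavone) is opened at O1–C2 of ring C to give 2-hydroxydeoxybenzoin 6 plus a one-carbon unit (DMF-DMA). Ring C is the only ring made and is closed last.
2. 6 comes from deoxybenzoin 4 by cutting the aryl C8a–O1 bond: a ketone-directed ortho C–H to C–O oxygenation (key step, proposed new Rh-catalysed benzoyloxylation with dibenzoyl peroxide).
3. 4 comes from (3,4,5-trimethoxyphenyl)acetic acid 1 and methyl 3,4,5-trimethoxybenzoate 2 by Claisen acylation and decarboxylation.
4. Rings A and B are both bought as the cheap 3,4,5-trimethoxyphenyl pattern. The 6,7,8-oxygenation of ring A arises because the new oxygen enters ortho to the carbonyl, which avoids the costlier 2,3,4-trimethoxyphenol.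

Assumption: the target has no stereocentre, stereogenic axis or double-bond isomerism, so it is one achiral compound and no stereocontrol is needed.

**Step 1**
Reactants: 1 (3,4,5-trimethoxyphenyl)acetic acid; 2 methyl 3,4,5-trimethoxybenzoate
Product: 4 deoxybenzoin 1,2-bis(3,4,5-trimethoxyphenyl)ethan-1-one, via β-keto acid 3 (not isolated)
Conditions: t-BuMgCl (3.1 equiv), THF, 0 → 60 °C, 1 h; 2 (1.0 equiv), 60 °C, 3 h; then 3 M HCl, 50 °C, 1 h
Reagents that add atoms: none
Why: Ivanov-type Claisen condensation followed by decarboxylation: the chloromagnesium enediolate of 1, ArCH=C(OMgCl)2, is C-acylated by the non-enolisable ester 2, the chelated β-keto carboxylate resists further addition, and acidification gives β-keto acid 3, which loses CO2 on warming; no stereocentre remains.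

**Step 2**
Reactants: 4 deoxybenzoin 1,2-bis(3,4,5-trimethoxyphenyl)ethan-1-one
Product: 6 2-hydroxydeoxybenzoin 1-(2-hydroxy-3,4,5-trimethoxyphenyl)-2-(3,4,5-trimethoxyphenyl)ethan-1-one, via aryl benzoate 5 (not isolated)
Conditions: [(C5Me5)Rh(MeCN)3](SbF6)2 (5 mol%), NaOPiv (15 mol%), (PhCO2)2 (1.2 equiv, in portions), ClCH2CH2Cl, N2, 60 °C, 12 h; then NH3 (7 M in MeOH), 23 °C, 2 h
Reagents that add atoms: dibenzoyl peroxide, O=C(OOC(=O)c1ccccc1)c1ccccc1
Why: Proposed new method: a ketone-directed ortho C–H benzoyloxylation in which dibenzoyl peroxide is both oxygen source and internal oxidant; the ketone oxygen binds the cationic (C5Me5)Rh(OPiv) fragment (trivalent rhodium), and carboxylate-assisted metalation cleaves the only C–H that gives a five-membered rhodacycle (C2–H of the aroyl ring; its two ortho sites are equivalent, and ring B would need a six-membered metallacycle); the aryl–Rh bond then opens the weak O–O bond (oxidative addition to pentavalent rhodium and C–O reductive elimination, or SN2-type attack at oxygen), giving aryl benzoate 5 and a (C5Me5)Rh(O2CPh) species that is the base for the next C–H cleavage, so no external oxidant or strong acid is needed and the electron-rich rings and benzylic CH2 meet only a two-electron, inner-sphere oxidant; ammonolysis then frees phenol 6 without the enolate chemistry (Baker–Venkataraman benzoyl shift) that alkoxide bases could trigger; no stereocentre is formed; the closest known reaction types are [(C5Me5)RhCl2]2/AgSbF6- and [(C5Me5)IrCl2]2/AgNTf2-catalysed C–H halogenation with N-halosuccinimides and C–H amidation with azides or dioxazolones directed by weakly coordinating carbonyl groups, and Pd(OAc)2-catalysed pyridine-directed C–H acyloxylation with peroxides; to my knowledge, acyloxy transfer from a diacyl peroxide to a ketone-derived rhodacycle has not been shown.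

**Step 3**
Reactants: 6 2-hydroxydeoxybenzoin 1-(2-hydroxy-3,4,5-trimethoxyphenyl)-2-(3,4,5-trimethoxyphenyl)ethan-1-one
Product: 8 isoflavone 6,7,8-trimethoxy-3-(3,4,5-trimethoxyphenyl)-4H-chromen-4-one (target), via hydroxy enaminone 7 (not isolated)
Conditions: Me2NCH(OMe)2 (3 equiv), toluene, 100 °C, 4 h
Reagents that add atoms: N,N-dimethylformamide dimethyl acetal, COC(OC)N(C)C
Why: Standard deoxybenzoin isoflavone synthesis: DMF-DMA condenses at the doubly activated CH2 to enaminone 7, whose phenol closes ring C by intramolecular oxa-Michael addition and elimination of dimethylamine, forming the O1–C2 bond; no stereocentre is created.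

**Compound list**
1 | (3,4,5-trimethoxyphenyl)acetic acid | COc1cc(CC(=O)O)cc(OC)c1OC | starting material
2 | methyl 3,4,5-trimethoxybenzoate | COC(=O)c1cc(OC)c(OC)c(OC)c1 | starting material
3 | 3-oxo-2,3-bis(3,4,5-trimethoxyphenyl)propanoic acid (racemic; present as its magnesium salt, formed and consumed in the flask) | COc1cc(C(C(=O)O)C(=O)c2cc(OC)c(OC)c(OC)c2)cc(OC)c1OC | intermediate
4 | 1,2-bis(3,4,5-trimethoxyphenyl)ethan-1-one | COc1cc(CC(=O)c2cc(OC)c(OC)c(OC)c2)cc(OC)c1OC | intermediate
5 | 2,3,4-trimethoxy-6-[2-(3,4,5-trimethoxyphenyl)acetyl]phenyl benzoate (formed and consumed in the flask) | COc1cc(CC(=O)c2cc(OC)c(OC)c(OC)c2OC(=O)c2ccccc2)cc(OC)c1OC | intermediate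
6 | 1-(2-hydroxy-3,4,5-trimethoxyphenyl)-2-(3,4,5-trimethoxyphenyl)ethan-1-one | COc1cc(CC(=O)c2cc(OC)c(OC)c(OC)c2O)cc(OC)c1OC | intermediate
7 | (E)-3-(dimethylamino)-1-(2-hydroxy-3,4,5-trimethoxyphenyl)-2-(3,4,5-trimethoxyphenyl)prop-2-en-1-one (formed and consumed in the flask; alkene geometry is immaterial) | CN(C)/C=C(\c1cc(OC)c(OC)c(OC)c1)C(=O)c1cc(OC)c(OC)c(OC)c1O | intermediate
8 | 6,7,8-trimethoxy-3-(3,4,5-trimethoxyphenyl)-4H-chromen-4-one (CNP0330610.0) | COc1cc(-c2coc3c(OC)c(OC)c(OC)cc3c2=O)cc(OC)c1OC | target

**Step count**
Total steps: 3. Longest linear sequence: 3 steps.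

**Steps most likely to fail, with fallbacks**

Most at risk is step 2, the proposed new C–H benzoyloxylation. The ketone is a weak donor and the C–H to be cleaved is flanked by a methoxy group, so turnover may be low. Benzoyloxy radicals from thermal peroxide homolysis could attack ring B or the benzylic CH2. A rhodium enolate could give α-benzoyloxylation. The second ortho C–H could also be oxygenated. The fallback uses known chemistry and a different approach: the phenol oxygen is bought in rather than made by C–H oxidation. It sets out from compound 1 and comes back to the route at compound 6. Compound 1 and commercial 2,3,4-trimethoxyphenol F1 are heated in neat BF3·OEt2 at 85 °C, the classical Friedel–Crafts/Fries-type ortho-acylation of a phenol by an arylacetic acid. Work-up with aqueous NaOAc breaks the BF2 chelate and gives 6 directly. Acylation goes to the only position ortho to the hydroxyl, and compounds 2 to 5 are then not needed.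

Second is step 1. Enediolate formation from the electron-rich acid may be incomplete, or t-BuMgCl may attack ester 2, leaving mixtures. The fallback sets out from compound 1 and comes back at compound 4. Compound 1 is activated with 1,1'-carbonyldiimidazole and treated with MeNHOMe·HCl (CH2Cl2, 23 °C) to give N-methoxy-N-methyl-2-(3,4,5-trimethoxyphenyl)acetamide F2. Addition of (3,4,5-trimethoxyphenyl)magnesium bromide F3 (commercial THF solution, or from 5-bromo-1,2,3-trimethoxybenzene and Mg) at −20 to 0 °C and NH4Cl work-up gives 4. This is a Weinreb ketone synthesis: an aryl nucleophile adds to an arylacetyl electrophile instead of an enolate being acylated.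

Third is step 3. DMF-DMA can O-methylate the phenol, or the reaction can stall at enaminone 7. The fallback sets out from compound 6 and comes back at compound 8. C-formylation of 6 with ethyl formate and NaH (THF, 0 → 23 °C) gives 2-hydroxy-6,7,8-trimethoxy-3-(3,4,5-trimethoxyphenyl)chroman-4-one F4, a cyclic hemiacetal obtained as a mixture of racemic diastereomers. Dehydration with AcOH and catalytic H2SO4 at 80 °C removes both stereocentres and gives 8, the classical formate route to isoflavones.

**Further compounds**
F1 | step 2 | 2,3,4-trimethoxyphenol | COc1ccc(O)c(OC)c1OC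
F2 | step 1 | N-methoxy-N-methyl-2-(3,4,5-trimethoxyphenyl)acetamide | CON(C)C(=O)Cc1cc(OC)c(OC)c(OC)c1
F3 | step 1 | (3,4,5-trimethoxyphenyl)magnesium bromide | COc1cc([Mg]Br)cc(OC)c1OC
F4 | step 3 | 2-hydroxy-6,7,8-trimethoxy-3-(3,4,5-trimethoxyphenyl)chroman-4-one (mixture of racemic diastereomers) | COc1cc(C2C(O)Oc3c(OC)c(OC)c(OC)cc3C2=O)cc(OC)c1OC
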